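**Plan**

1. Numbering used throughout: seven-membered ring C1 (ester carbinol), C2, C3 (C(CH3)OH), C4, C5, C6, C7 (CH-isopropyl); five-membered ring C5, C8, C9 (C-CH3), C10, C6.
2. Retrosynthesis: remove the C1 ester and the C8/C9 epoxide oxygen, cut C9–CH3 back to a C9 ketone, then cut C5–C6, C8–C9 and C9–C10 together. This is possible because C9 sits between C8 and C10 of the five-membered ring and can be carbon monoxide, while C8–C5 maps onto an alkyne and C7–C6–C10 onto an allene.
3. The open-chain allenyne is cut at C7–isopropyl (SN2′), C1–C7 (acetylide addition) and C3–C4 (ketone propargylation).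
4. Forward: the chain is joined in the order C3–C4, C1–C7, C7–isopropyl; one rhodium-catalysed cyclocarbonylation closes the seven- and five-membered rings together; stepwise reduction, C9 methylation, esterification and epoxidation finish.
5. Stereochemistry: C3 from a copper-catalysed enantioselective propargylation; C1 from a Noyori transfer hydrogenation (reagent control); C7 by hydride delivery anti to the C1 silyl ether; C6 by equilibration; C5 by dissolving-metal protonation (trans fusion); C8/C9 by epoxidation directed by the C3 hydroxyl.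

Key step: step 8

Assumption: the ligand antipode in step 1 is the one giving 3R, and that quoted in step 5 is the one expected from the usual facial model of this catalyst; if a sense proves opposite, the mirror-image ligand is used.

**Route**

Step 1
Reactants: 1 4,4-dimethoxybutan-2-one; 2 allenylboronic acid pinacol ester
Product: 3 (3R)-1,1-dimethoxy-3-methylhex-5-yn-3-ol
Conditions: CuOAc (5 mol%), chiral bisphospholane of the Ph-BPE type (6 mol%, antipode giving 3R), LiOiPr (0.5 equiv), iPrOH (1 equiv), CH2Cl2, −75 °C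
Reagents that add atoms: none
Why: Copper-catalysed enantioselective propargylation of a ketone, in which boron-to-copper exchange gives an allenylcopper that adds through its γ-carbon to the ketone face selected by the chiral bisphosphine, setting C3 as R.

Step 2
Reactants: 3 (3R)-1,1-dimethoxy-3-methylhex-5-yn-3-ol
Product: 6 (3R)-3-methyl-3-(triethylsilyloxy)hex-5-ynal, via silyl ether acetal 4 (not isolated), via collidinium salt 5 (not isolated)
Conditions: TESOTf (3 equiv), 2,4,6-collidine (4.5 equiv), CH2Cl2, 0 °C; then H2O, rt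
Reagents that add atoms: triethylsilyl triflate, CC[Si](CC)(CC)OS(=O)(=O)C(F)(F)F; water, O
Why: Silyl triflate silylation of the tertiary alcohol followed in the same flask by the silyl triflate–collidine cleavage of the dimethyl acetal (a pyridinium N,O-acetal that water hydrolyses) should unmask the aldehyde without acid, so the tertiary silyl ether survives.

Step 3
Reactants: 6 (3R)-3-methyl-3-(triethylsilyloxy)hex-5-ynal; 7 3-methoxyprop-1-yne
Product: 8 (6R)-1-methoxy-6-methyl-6-(triethylsilyloxy)nona-2,8-diyn-4-ol (both C4 epimers)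
Conditions: 7, n-BuLi, THF, −78 °C; then 6, −78 °C
Reagents that add atoms: none
Why: 1,2-Addition of a lithium acetylide to the aldehyde forms the C1–C7 bond, and the configuration of the new carbinol does not matter because it is oxidised in the next step.

Step 4
Reactants: 8 (6R)-1-methoxy-6-methyl-6-(triethylsilyloxy)nona-2,8-diyn-4-ol
Product: 9 (6R)-1-methoxy-6-methyl-6-(triethylsilyloxy)nona-2,8-diyn-4-one
Conditions: Dess–Martin periodinane, CH2Cl2, 0 °C to rt
Reagents that add atoms: none
Why: Dess–Martin oxidation of a propargylic alcohol gives the ynone under near-neutral conditions that spare the silyl ether and the terminal alkyne.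

Step 5
Reactants: 9 (6R)-1-methoxy-6-methyl-6-(triethylsilyloxy)nona-2,8-diyn-4-one
Product: 10 (4R,6R)-1-methoxy-6-methyl-6-(triethylsilyloxy)nona-2,8-diyn-4-ol
Conditions: Ru[(R,R)-TsDPEN](p-cymene) (2 mol%), iPrOH, rt
Reagents that add atoms: none
Why: Noyori asymmetric transfer hydrogenation of an ynone, in which the chiral diamine catalyst distinguishes the alkynyl from the alkyl side and should set the carbinol (C1 of the plan) as R under reagent control, independent of the remote C3 centre.

Step 6
Reactants: 10 (4R,6R)-1-methoxy-6-methyl-6-(triethylsilyloxy)nona-2,8-diyn-4-ol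
Product: 11 (4R,6R)-6-methyl-3-(propan-2-yl)-6-(triethylsilyloxy)nona-1,2-dien-8-yn-4-ol
Conditions: iPrMgCl (4 equiv), CuI (20 mol%), Et2O/THF, −30 °C to rt
Reagents that add atoms: isopropylmagnesium chloride, CC(C)[Mg]Cl
Why: Copper-catalysed SN2′ substitution of a 4-methoxyalk-2-yn-1-ol by a Grignard reagent (alkoxide-directed carbometalation, then β-elimination of methoxide) should place isopropyl on the alkyne carbon next to the carbinol and turn the other alkyne carbon into the allene centre, leaving the carbinol configuration untouched.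

Step 7
Reactants: 11 (4R,6R)-6-methyl-3-(propan-2-yl)-6-(triethylsilyloxy)nona-1,2-dien-8-yn-4-ol
Product: 12 (4R,6R)-4-(tert-butyldimethylsilyloxy)-6-methyl-3-(propan-2-yl)-6-(triethylsilyloxy)nona-1,2-dien-8-yne
Conditions: TBSOTf, 2,6-lutidine, CH2Cl2, −78 to 0 °C
Reagents that add atoms: tert-butyldimethylsilyl triflate, CC(C)(C)[Si](C)(C)OS(=O)(=O)C(F)(F)F
Why: Silyl triflate silylation protects the hindered secondary allenyl carbinol with a bulky group that later shields one face of C7.

Step 8
Reactants: 12 (4R,6R)-4-(tert-butyldimethylsilyloxy)-6-methyl-3-(propan-2-yl)-6-(triethylsilyloxy)nona-1,2-dien-8-yne; 13 carbon monoxide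
Product: 14 (1R,3R)-1-(tert-butyldimethylsilyloxy)-7-isopropyl-3-methyl-3-(triethylsilyloxy)bicyclo[5.3.0]deca-5(8),6-dien-9-one
Conditions: [Rh(CO)2Cl]2 (5 mol%), CO (1 atm), toluene, 90 °C
Reagents that add atoms: none
Why: Monovalent rhodium binds the alkyne and the distal C6=C10 bond of the allene and undergoes oxidative cyclometalation to a trivalent rhodacyclopentene, which forms C5–C6 and so closes the seven-membered ring (C5, C4, C3, C2, C1, C7, C6) across the four-atom tether; CO insertion and reductive elimination then form C8–C9 and C9–C10 and close the cyclopentenone (C5, C8, C9, C10, C6) in a [2+2+1] mode. The closest known reaction is the rhodium-catalysed allenic Pauson–Khand reaction of allenynes, which gives 4-alkylidenecyclopentenones fused to seven-membered rings. No stereocentre is created: C5, C6 and C7 are sp2 in the product, the geometry of the tetrasubstituted C6=C7 alkene is fixed by the ring, and C1 and C3 are spectators. The selectivity needed is reaction at the distal rather than the proximal allene bond, and it is secured by the rhodium catalyst (Mo(CO)6 would favour the proximal bond and a bicyclo[4.3.0] α-methylene ketone), by the 1,1-disubstitution at C7 and by the tether length. The CO atmosphere should suppress the rhodium Alder-ene cycloisomerisation that the allylic hydrogen of the isopropyl group would otherwise allow, and the quaternary C3 assists closure through the Thorpe–Ingold effect.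

Step 9
Reactants: 14 (1R,3R)-1-(tert-butyldimethylsilyloxy)-7-isopropyl-3-methyl-3-(triethylsilyloxy)bicyclo[5.3.0]deca-5(8),6-dien-9-one
Product: 16 (1R,3R,6S,7S)-1-(tert-butyldimethylsilyloxy)-7-isopropyl-3-methyl-3-(triethylsilyloxy)bicyclo[5.3.0]dec-5(8)-en-9-one, via deconjugated enone 15 (not isolated)
Conditions: [(Ph3P)CuH]6 (0.5 equiv), H2O (5 equiv), degassed benzene/THF, rt; then DBU (0.3 equiv), CH2Cl2, rt
Reagents that add atoms: none
Why: Conjugate reduction by Stryker's reagent at the vinylogous terminus (1,6-reduction, the hydride counterpart of cuprate 1,6-addition to linear dienones) should deliver hydride to C7 from the face opposite the pseudo-axial C1 silyl ether (7S), after which DBU moves the alkene into conjugation and lets C6 settle through the dienolate in the arrangement with C10 and isopropyl trans on the seven-membered ring.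

Step 10
Reactants: 16 (1R,3R,6S,7S)-1-(tert-butyldimethylsilyloxy)-7-isopropyl-3-methyl-3-(triethylsilyloxy)bicyclo[5.3.0]dec-5(8)-en-9-one
Product: 18 (1R,3R,5S,6R,7S)-1-(tert-butyldimethylsilyloxy)-7-isopropyl-3-methyl-3-(triethylsilyloxy)bicyclo[5.3.0]dec-8-en-9-yl triflate, via lithium enolate 17 (not isolated)
Conditions: Li (2.2 equiv), t-BuOH (1.0 equiv), NH3/THF, −78 °C; evaporate NH3; PhNTf2 (1.5 equiv), THF, −78 °C to rt
Reagents that add atoms: N-phenylbis(trifluoromethanesulfonimide), O=S(=O)(N(c1ccccc1)S(=O)(=O)C(F)(F)F)C(F)(F)F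
Why: Dissolving-metal reduction of the enone should protonate the pyramidal C5 carbanion in the more stable trans-fused arrangement (C5–H anti to C6–H) and leaves the C9 enolate with its double bond fixed towards C8, which the triflimide O-sulfonylates (regiospecific enolate trapping as the enol triflate).

Step 11
Reactants: 18 (1R,3R,5S,6R,7S)-1-(tert-butyldimethylsilyloxy)-7-isopropyl-3-methyl-3-(triethylsilyloxy)bicyclo[5.3.0]dec-8-en-9-yl triflate
Product: 19 (1R,3R,5S,6R,7S)-1-(tert-butyldimethylsilyloxy)-7-isopropyl-3,9-dimethyl-3-(triethylsilyloxy)bicyclo[5.3.0]dec-8-ene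
Conditions: MeMgBr, Fe(acac)3 (5 mol%), THF/NMP, −30 to 0 °C
Reagents that add atoms: methylmagnesium bromide, C[Mg]Br
Why: Iron-catalysed Kumada-type cross-coupling of an alkenyl triflate with a methyl Grignard reagent replaces the triflate by methyl at C9 without moving the C8=C9 alkene.

Step 12
Reactants: 19 (1R,3R,5S,6R,7S)-1-(tert-butyldimethylsilyloxy)-7-isopropyl-3,9-dimethyl-3-(triethylsilyloxy)bicyclo[5.3.0]dec-8-ene
Product: 20 (1R,3R,5S,6R,7S)-7-isopropyl-3,9-dimethylbicyclo[5.3.0]dec-8-ene-1,3-diol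
Conditions: Bu4NF (5 equiv), THF, rt to 50 °C
Reagents that add atoms: none
Why: Fluoride-mediated desilylation removes both silyl ethers at a stage where only an unactivated alkene is present.

Step 13
Reactants: 21 3-hydroxy-4-methoxybenzoic acid (isovanillic acid)
Product: 22 3-acetoxy-4-methoxybenzoic acid
Conditions: Ac2O, pyridine, rt; then H2O
Reagents that add atoms: acetic anhydride, CC(=O)OC(C)=O
Why: Acetylation masks the phenol so that the acid can be activated without self-condensation, and the aqueous finish hydrolyses any mixed anhydride.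

Step 14
Reactants: 20 (1R,3R,5S,6R,7S)-7-isopropyl-3,9-dimethylbicyclo[5.3.0]dec-8-ene-1,3-diol; 22 3-acetoxy-4-methoxybenzoic acid
Product: 24 (1R,3R,5S,6R,7S)-3-hydroxy-7-isopropyl-3,9-dimethylbicyclo[5.3.0]dec-8-en-1-yl 3-acetoxy-4-methoxybenzoate, via acid chloride 23 (not isolated)
Conditions: 22, (COCl)2, DMF (cat.), CH2Cl2, 0 °C to rt, concentrate; then 20, Et3N, DMAP, CH2Cl2, 0 °C to rt
Reagents that add atoms: none
Why: DMAP-catalysed acylation with an aroyl chloride should esterify the secondary C1 hydroxyl selectively, because the tertiary C3 hydroxyl is far slower to acylate.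

Step 15
Reactants: 24 (1R,3R,5S,6R,7S)-3-hydroxy-7-isopropyl-3,9-dimethylbicyclo[5.3.0]dec-8-en-1-yl 3-acetoxy-4-methoxybenzoate
Product: 25 (1R,3R,5S,6R,7S,8S,9R)-8,9-epoxy-3-hydroxy-7-isopropyl-3,9-dimethylbicyclo[5.3.0]decan-1-yl 3-acetoxy-4-methoxybenzoate
Conditions: VO(acac)2 (10 mol%), t-BuOOH (2 equiv, decane solution), CH2Cl2, 0 °C to rt
Reagents that add atoms: tert-butyl hydroperoxide, CC(C)(C)OO
Why: Hydroxyl-directed vanadium-catalysed epoxidation, in which the C3 hydroxyl (bishomoallylic to C8=C9 and on the same face as the C1 ester and the isopropyl group) binds vanadium and should deliver the peroxide oxygen to that face, setting 8S and 9R.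

Step 16
Reactants: 25 (1R,3R,5S,6R,7S,8S,9R)-8,9-epoxy-3-hydroxy-7-isopropyl-3,9-dimethylbicyclo[5.3.0]decan-1-yl 3-acetoxy-4-methoxybenzoate
Product: 26 (1R,3R,5S,6R,7S,8S,9R)-8,9-epoxy-3-hydroxy-7-isopropyl-3,9-dimethylbicyclo[5.3.0]decan-1-yl 3-hydroxy-4-methoxybenzoate (CNP0106636.1)
Conditions: pyrrolidine (3 equiv), CH2Cl2, 0 °C
Reagents that add atoms: none
Why: Aminolysis of the aryl acetate is much faster than attack on the hindered alkyl benzoate or on the epoxide, so the phenol should be freed without touching either.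

**Compound list**

Locants of the bicyclic compounds follow the numbering of the plan.

1 | 4,4-dimethoxybutan-2-one | CC(=O)CC(OC)OC | starting material
2 | allenylboronic acid pinacol ester | C=C=CB1OC(C)(C)C(C)(C)O1 | starting material
3 | (3R)-1,1-dimethoxy-3-methylhex-5-yn-3-ol | C#CC[C@@](C)(O)CC(OC)OC | intermediate
4 | triethyl{[(3R)-1,1-dimethoxy-3-methylhex-5-yn-3-yl]oxy}silane (formed in the flask) | C#CC[C@@](C)(O[Si](CC)(CC)CC)CC(OC)OC | intermediate
5 | 1-[(3R)-1-methoxy-3-methyl-3-(triethylsilyloxy)hex-5-yn-1-yl]-2,4,6-trimethylpyridinium triflate (formed in the flask, both epimers at the N,O-acetal carbon) | C#CC[C@@](C)(O[Si](CC)(CC)CC)CC(OC)[n+]1c(C)cc(C)cc1C.[O-]S(=O)(=O)C(F)(F)F | intermediate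
6 | (3R)-3-methyl-3-(triethylsilyloxy)hex-5-ynal | C#CC[C@@](C)(O[Si](CC)(CC)CC)CC=O | intermediate
7 | 3-methoxyprop-1-yne | C#CCOC | starting material
8 | (6R)-1-methoxy-6-methyl-6-(triethylsilyloxy)nona-2,8-diyn-4-ol (both C4 epimers) | C#CC[C@@](C)(O[Si](CC)(CC)CC)CC(O)C#CCOC | intermediate
9 | (6R)-1-methoxy-6-methyl-6-(triethylsilyloxy)nona-2,8-diyn-4-one | C#CC[C@@](C)(O[Si](CC)(CC)CC)CC(=O)C#CCOC | intermediate
10 | (4R,6R)-1-methoxy-6-methyl-6-(triethylsilyloxy)nona-2,8-diyn-4-ol | C#CC[C@@](C)(O[Si](CC)(CC)CC)C[C@@H](O)C#CCOC | intermediate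
11 | (4R,6R)-6-methyl-3-(propan-2-yl)-6-(triethylsilyloxy)nona-1,2-dien-8-yn-4-ol | C#CC[C@@](C)(O[Si](CC)(CC)CC)C[C@@H](O)C(C(C)C)=C=C | intermediate
12 | (4R,6R)-4-(tert-butyldimethylsilyloxy)-6-methyl-3-(propan-2-yl)-6-(triethylsilyloxy)nona-1,2-dien-8-yne (allenyne) | C#CC[C@@](C)(O[Si](CC)(CC)CC)C[C@@H](O[Si](C)(C)C(C)(C)C)C(C(C)C)=C=C | intermediate
13 | carbon monoxide | [C-]#[O+] | starting material
14 | (1R,3R)-1-(tert-butyldimethylsilyloxy)-7-isopropyl-3-methyl-3-(triethylsilyloxy)bicyclo[5.3.0]deca-5(8),6-dien-9-one (C9 ketone, C8=C5 and C6=C7 alkenes) | O=C1C=C2C[C@@](C)(O[Si](CC)(CC)CC)C[C@@H](O[Si](C)(C)C(C)(C)C)C(C(C)C)=C2C1 | intermediate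
15 | (1R,3R,7S)-1-(tert-butyldimethylsilyloxy)-7-isopropyl-3-methyl-3-(triethylsilyloxy)bicyclo[5.3.0]dec-5-en-9-one (C5=C6 alkene, formed in the flask) | CC(C)(C)[Si](C)(C)O[C@@H]1C[C@](C)(O[Si](CC)(CC)CC)CC2=C(CC(=O)C2)[C@@H]1C(C)C | intermediate
16 | (1R,3R,6S,7S)-1-(tert-butyldimethylsilyloxy)-7-isopropyl-3-methyl-3-(triethylsilyloxy)bicyclo[5.3.0]dec-5(8)-en-9-one (C6–H and C7–H trans) | CC(C)(C)[Si](C)(C)O[C@@H]1C[C@](C)(O[Si](CC)(CC)CC)CC2=CC(=O)C[C@H]2[C@@H]1C(C)C | intermediate
17 | lithium (1R,3R,5S,6R,7S)-1-(tert-butyldimethylsilyloxy)-7-isopropyl-3-methyl-3-(triethylsilyloxy)bicyclo[5.3.0]dec-8-en-9-olate (trans-fused, formed in the flask) | CC(C)(C)[Si](C)(C)O[C@@H]1C[C@](C)(O[Si](CC)(CC)CC)C[C@@H]2C=C([O-])C[C@H]2[C@@H]1C(C)C.[Li+] | intermediate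
18 | (1R,3R,5S,6R,7S)-1-(tert-butyldimethylsilyloxy)-7-isopropyl-3-methyl-3-(triethylsilyloxy)bicyclo[5.3.0]dec-8-en-9-yl triflate (trans-fused; C6 has the same spatial arrangement as in 16, the descriptor changes with CIP priority) | CC(C)(C)[Si](C)(C)O[C@@H]1C[C@](C)(O[Si](CC)(CC)CC)C[C@@H]2C=C(OS(=O)(=O)C(F)(F)F)C[C@H]2[C@@H]1C(C)C | intermediate
19 | (1R,3R,5S,6R,7S)-1-(tert-butyldimethylsilyloxy)-7-isopropyl-3,9-dimethyl-3-(triethylsilyloxy)bicyclo[5.3.0]dec-8-ene | CC(C)(C)[Si](C)(C)O[C@@H]1C[C@](C)(O[Si](CC)(CC)CC)C[C@@H]2C=C(C)C[C@H]2[C@@H]1C(C)C | intermediate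
20 | (1R,3R,5S,6R,7S)-7-isopropyl-3,9-dimethylbicyclo[5.3.0]dec-8-ene-1,3-diol | O[C@@H]1C[C@](C)(O)C[C@@H]2C=C(C)C[C@H]2[C@@H]1C(C)C | intermediate
21 | 3-hydroxy-4-methoxybenzoic acid (isovanillic acid) | COc1ccc(C(=O)O)cc1O | starting material
22 | 3-acetoxy-4-methoxybenzoic acid | COc1ccc(C(=O)O)cc1OC(C)=O | intermediate
23 | 3-acetoxy-4-methoxybenzoyl chloride (formed in the flask) | COc1ccc(C(=O)Cl)cc1OC(C)=O | intermediate
24 | (1R,3R,5S,6R,7S)-3-hydroxy-7-isopropyl-3,9-dimethylbicyclo[5.3.0]dec-8-en-1-yl 3-acetoxy-4-methoxybenzoate | COc1ccc(C(=O)O[C@@H]2C[C@](C)(O)C[C@@H]3C=C(C)C[C@H]3[C@@H]2C(C)C)cc1OC(C)=O | intermediate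
25 | (1R,3R,5S,6R,7S,8S,9R)-8,9-epoxy-3-hydroxy-7-isopropyl-3,9-dimethylbicyclo[5.3.0]decan-1-yl 3-acetoxy-4-methoxybenzoate | COc1ccc(C(=O)O[C@@H]2C[C@](C)(O)C[C@H]3[C@@H](C[C@@]4(C)O[C@@H]34)[C@@H]2C(C)C)cc1OC(C)=O | intermediate
26 | (1R,3R,5S,6R,7S,8S,9R)-8,9-epoxy-3-hydroxy-7-isopropyl-3,9-dimethylbicyclo[5.3.0]decan-1-yl 3-hydroxy-4-methoxybenzoate (CNP0106636.1) | COc1ccc(C(=O)O[C@@H]2C[C@](C)(O)C[C@H]3[C@@H](C[C@@]4(C)O[C@@H]34)[C@@H]2C(C)C)cc1O | target

**Count and risks**

Total step count: 16. Longest linear sequence: 15 steps (steps 1 to 12 and 14 to 16, from 4,4-dimethoxybutan-2-one); step 13 prepares the acyl partner.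

Steps most likely to fail:

Step 9. Hydride may add to C5 (1,4-reduction) instead of C7, or reach C7 from the face of the silyl ether. The fallback sets out from 14 and returns at 16, and replaces hydride delivery by a dissolving-metal reduction, which in linear dienones protonates the δ-carbon. An allylic silyl ether next to C7 would be expelled from the reduced dienone, so both silyl groups are first removed with HF·pyridine in THF/pyridine to give the dienone diol F1. Li in NH3/THF at −78 °C (both hydroxyls present as lithium alkoxides, which do not leave), NH4Cl quench and catalytic DBU should then give the conjugated enone diol F2, with C7 protonated anti to the solvated C1 alkoxide and C6 equilibrated. TBSCl/imidazole in DMF should silylate only the secondary hydroxyl to give the C1 silyl ether F3, and TESOTf/2,6-lutidine on the tertiary hydroxyl returns 16.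

Step 10. The C5 carbanion may be protonated on the face that gives the cis ring fusion, or the enolate may exchange protons before it is sulfonylated. The fallback sets out from 16 and returns at 18, and sets C5 by hydroxyl-directed hydrogenation. Luche reduction (NaBH4, CeCl3·7H2O, MeOH, −78 °C) should attack C9 from the face away from the C6–C7 bond and give the allylic alcohol F4, with its hydroxyl on the face where the C5 hydrogen is wanted. Hydrogenation with [Ir(cod)(PCy3)(py)]PF6 under H2 in CH2Cl2 should add hydrogen syn to that hydroxyl and give the trans-fused alcohol F5. Dess–Martin oxidation gives the trans-fused ketone F6. KN(SiMe3)2 at −78 °C followed by PhNTf2 is expected to enolise towards the less hindered C8 (C10 is flanked by the isopropyl-bearing side) and give 18, with any C9=C10 regioisomer removed by chromatography.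

Step 15. The remote hydroxyl may fail to direct, so that oxygen arrives on the face syn to C5–H, or the epoxidation may be slow. The fallback sets out from 19 and returns at 25, and uses the intrinsic facial bias instead of opposing it. NBS in wet THF on the bis-silyl ether 19 (whose silylated C3 oxygen cannot intercept the bromonium ion) should place bromine on the more accessible face and water at the tertiary C9 from the opposite face, giving the bromohydrin F7. K2CO3 in MeOH closes the ring with inversion at C8 and gives the bis-silyl epoxide F8 on the required face. Bu4NF removes both silyl groups to give the epoxy diol F9, and acylation of its C1 hydroxyl with acid chloride 23 (Et3N, DMAP, CH2Cl2) gives 25.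

**Further compounds**

F1 | step 9 | (1R,3R)-1,3-dihydroxy-7-isopropyl-3-methylbicyclo[5.3.0]deca-5(8),6-dien-9-one | O=C1C=C2C[C@@](C)(O)C[C@@H](O)C(C(C)C)=C2C1
F2 | step 9 | (1R,3R,6S,7S)-1,3-dihydroxy-7-isopropyl-3-methylbicyclo[5.3.0]dec-5(8)-en-9-one | O[C@@H]1C[C@](C)(O)CC2=CC(=O)C[C@H]2[C@@H]1C(C)C
F3 | step 9 | (1R,3R,6S,7S)-1-(tert-butyldimethylsilyloxy)-3-hydroxy-7-isopropyl-3-methylbicyclo[5.3.0]dec-5(8)-en-9-one | CC(C)(C)[Si](C)(C)O[C@@H]1C[C@](C)(O)CC2=CC(=O)C[C@H]2[C@@H]1C(C)C
F4 | step 10 | C9 allylic alcohol of 16, hydroxyl on the face of the C6–C7 bond (1-(tert-butyldimethylsilyloxy)-7-isopropyl-3-methyl-3-(triethylsilyloxy)bicyclo[5.3.0]dec-5(8)-en-9-ol) | CC(C)(C)[Si](C)(C)O[C@@H]1C[C@](C)(O[Si](CC)(CC)CC)CC2=C[C@@H](O)C[C@H]2[C@@H]1C(C)C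
F5 | step 10 | trans-fused 1-(tert-butyldimethylsilyloxy)-7-isopropyl-3-methyl-3-(triethylsilyloxy)bicyclo[5.3.0]decan-9-ol (C5–H syn to the C9 hydroxyl and anti to C6–H) | CC(C)(C)[Si](C)(C)O[C@@H]1C[C@](C)(O[Si](CC)(CC)CC)C[C@@H]2C[C@@H](O)C[C@H]2[C@@H]1C(C)C
F6 | step 10 | trans-fused 1-(tert-butyldimethylsilyloxy)-7-isopropyl-3-methyl-3-(triethylsilyloxy)bicyclo[5.3.0]decan-9-one | CC(C)(C)[Si](C)(C)O[C@@H]1C[C@](C)(O[Si](CC)(CC)CC)C[C@@H]2CC(=O)C[C@H]2[C@@H]1C(C)C
F7 | step 15 | 8-bromo-1-(tert-butyldimethylsilyloxy)-7-isopropyl-3,9-dimethyl-3-(triethylsilyloxy)bicyclo[5.3.0]decan-9-ol (bromine syn to C5–H, C9 hydroxyl on the opposite face) | CC(C)(C)[Si](C)(C)O[C@@H]1C[C@](C)(O[Si](CC)(CC)CC)C[C@@H]2[C@@H](Br)[C@](C)(O)C[C@H]2[C@@H]1C(C)C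
F8 | step 15 | (1R,3R,5S,6R,7S,8S,9R)-1-(tert-butyldimethylsilyloxy)-8,9-epoxy-7-isopropyl-3,9-dimethyl-3-(triethylsilyloxy)bicyclo[5.3.0]decane | CC(C)(C)[Si](C)(C)O[C@@H]2C[C@](C)(O[Si](CC)(CC)CC)C[C@H]3[C@@H](C[C@@]4(C)O[C@@H]34)[C@@H]2C(C)C
F9 | step 15 | (1R,3R,5S,6R,7S,8S,9R)-8,9-epoxy-7-isopropyl-3,9-dimethylbicyclo[5.3.0]decane-1,3-diol | O[C@@H]2C[C@](C)(O)C[C@H]3[C@@H](C[C@@]4(C)O[C@@H]34)[C@@H]2C(C)C
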